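C1 is the ring ketone, C2 bears the CH2OH carbon, C3 is =CH, C4 is CH2, C5 is quaternary (CH3 and side chain), C6 bears the alkenyl ester, C7 bears the acetonyl group.
Cuts, last-formed bond first: the C–OOH bond (H2O2 on an allylic sulfonate), the carbinol–isopropenyl C–C bond (aldehyde alkenylation), the alkenyl C–O bond of the enol ester (alkenyl iodide plus senecioate), then ring bonds C1–C2 and C3–C4.
Enabling feature: C2, C3 and the CH2OH carbon form a propiolate-shaped three-carbon unit between C1 and C4 of the seven-membered ring. Removing it and joining C1 to C4 leaves a cyclopentanone (C1, C4, C5, C6, C7) that already carries all three ring stereocentres.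
Forward order: the five-membered ring is bought as a silyloxycyclopentenone and substituted at C6, C7 and C5. Its C1=C4 pyrrolidine enamine takes up methyl propiolate by [2+2], the cyclobutene opens to the seven-membered ring, and the side chains are finished last.
Stereochemistry: the silyloxy centre of the starting enone steers C6, and C6 steers C7 and the quaternary C5, each new group entering anti to its neighbour. The side-chain centre comes from a ligand-controlled aldehyde alkenylation and is inverted in the peroxide displacement.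

Key step: step 6

Drawing convention: with the ring drawn so that C5, C4, (C3, C2,) C1, C7, C6 run clockwise, β points to the viewer. Throughout, the C7 side chain is β, the C6 alkenyl group is α, the C5 chain (at first the silyloxy group) is β and the C5 methyl is α.
Choice of spectator groups: the C5 chain is carried as a 3-silyloxypropyl group, because a prenyl or isopropenyl alkene would outrun the alkenylsilane in the iododesilylation. The propargyl group is capped with SiMe3 so that no acidic C–H meets the organometallic steps.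
Assumption: the β-keto ester obtained after the key step is drawn as its chelated enol. Both antipodes of the oxazoline–sulfonamide ligand of step 16 are taken to be accessible, and the one that directs attack to the Si face of the aldehyde is meant.

Step 1
Reactants: 1 (E)-(2-bromoethenyl)trimethylsilane; 2 (S)-4-(tert-butyldimethylsilyloxy)cyclopent-2-en-1-one; 3 3-bromo-1-(trimethylsilyl)prop-1-yne
Product: 7 (2S,3R,4S)-4-(tert-butyldimethylsilyloxy)-3-[(E)-2-(trimethylsilyl)ethenyl]-2-[3-(trimethylsilyl)prop-2-ynyl]cyclopentan-1-one, via alkenyllithium 4 (not isolated), via mixed lithium zincate 5 (not isolated), via zinc enolate 6 (not isolated)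
Conditions: 1, t-BuLi (2 equiv), Et2O, −78 °C; Me2Zn, THF, −78 → 0 °C; 2, −78 °C; HMPA, 3, −78 → −40 °C; aq. NH4Cl
Reagents that add atoms: none
Why: Three-component coupling (tandem conjugate addition–enolate alkylation): the zincate should transfer its alkenyl group to C6 anti to the C5 silyloxy group, and the zinc enolate, which resists β-elimination, should be alkylated at C7 anti to the new C6 group, so both new centres derive from the one in 2.

Step 2
Reactants: 7 three-component ketone
Product: 8 (4R,5S)-4-[(E)-2-(trimethylsilyl)ethenyl]-5-[3-(trimethylsilyl)prop-2-ynyl]cyclopent-2-en-1-one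
Conditions: DBU, CH2Cl2, 0 °C
Reagents that add atoms: none
Why: E1cB elimination of the β-silyloxy group through the C4 enolate should give the C4=C5 enone, the low temperature keeping the doubly allylic C6–H in place and C7 in its favoured trans arrangement.

Step 3
Reactants: 8 disubstituted cyclopentenone
Product: 10 (4R,5S)-3-methyl-4-[(E)-2-(trimethylsilyl)ethenyl]-5-[3-(trimethylsilyl)prop-2-ynyl]cyclopent-2-en-1-one, via lithium enolate 9 (not isolated)
Conditions: Me2CuLi (from MeLi, CuI), Et2O, −78 °C; then PhS(Cl)=N-t-Bu, THF, −78 °C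
Reagents that add atoms: methyllithium, C[Li]
Why: Cuprate 1,4-addition followed in the same flask by Mukaiyama dehydrogenation (sulfur attack at C4 of the regiodefined enolate, then syn elimination of the sulfenamide) should place the methyl group on C5 and restore the enone, erasing the transient C5 centre.

Step 4
Reactants: 10 3-methylcyclopentenone; 11 (3-bromopropoxy)(tert-butyl)dimethylsilane
Product: 14 (2S,3R,4S)-4-[3-(tert-butyldimethylsilyloxy)propyl]-4-methyl-3-[(E)-2-(trimethylsilyl)ethenyl]-2-[3-(trimethylsilyl)prop-2-ynyl]cyclopentan-1-one, via Grignard reagent 12 (not isolated), via trimethylsilyl enol ether 13 (not isolated)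
Conditions: 11, Mg, THF; CuBr·SMe2 (20 mol %), Me3SiCl, HMPA, THF, −78 → −40 °C; then AcOH–H2O–THF, rt
Reagents that add atoms: none
Why: Copper-catalysed, chlorosilane-accelerated conjugate addition of a Grignard reagent to a β,β-disubstituted enone, in which the nucleophile should approach C5 anti to the adjacent 6α alkenyl group and so set the quaternary centre with the chain β and the methyl α.

Step 5
Reactants: 14 tetrasubstituted cyclopentanone
Product: 15 C1=C4 pyrrolidine enamine of 14 (1-pyrrolidinylcyclopentene with 5β-silyloxypropyl 5α-methyl 6α-silylethenyl 7β-silylpropargyl groups)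
Conditions: pyrrolidine (5 equiv), p-TsOH (cat.), benzene, reflux, 4 Å molecular sieves; evaporation, high vacuum
Reagents that add atoms: pyrrolidine, C1CCNC1
Why: Stork enamine formation should give the less substituted C1=C4 isomer because the C1=C7 isomer suffers allylic 1,3-strain between the pyrrolidine ring and the C7 side chain, and any equilibration at C7 returns the favoured 6,7-trans arrangement.

Step 6
Reactants: 15 pyrrolidine enamine; 16 methyl propiolate
Product: 18 methyl 2-(pyrrolidin-1-yl)cyclohepta-1,3-diene-1-carboxylate [C1(N)=C2(CO2Me)–C3H=C4H] carrying the C5–C7 substituents of 15 unchanged, via aminocyclobutene 17 (not isolated)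
Conditions: 16 (1.5 equiv), toluene, 0 °C → rt, then 80 °C
Reagents that add atoms: none
Why: The nucleophilic enamine carbon C4 adds to the unsubstituted terminus of 16 (the future C3), and the ester-bearing allenolate carbon (C2) then closes onto the iminium carbon C1, a stepwise polar [2+2] whose ring closure is 4-exo-trig and gives the cis-fused 1-aminobicyclo[3.2.0]hept-6-ene 17. In 17 the donor nitrogen on C1 and the acrylate acceptor across C2=C3 polarise the shared C1–C4 bond, which should break on warming in a push–pull assisted cyclobutene opening, so the seven-membered ring arises by ring expansion (cleavage of the fusion bond) and not by end-to-end closure, the zwitterionic character allowing the all-cis ring diene to form. The closest known reaction type is the two-carbon ring enlargement of cyclic ketone enamines with acetylenic esters, established for pyrrolidinocyclopentene and methyl propiolate. No stereocentre is created in 18: the transient centres C1 and C4 of 17 (addition expected on the α face, anti to the pseudoaxial C7 chain) return to sp2, and C5, C6 and C7 take no part. The step needs the C1=C4 enamine (secured by allylic 1,3-strain), the head-to-tail orientation (secured by the matched polarity of the partners) and chemoselectivity (the silylalkyne, alkenylsilane and silyl ether are inert to both partners). An aprotic, non-polar solvent and amine-free 15 are used so that the zwitterion closes and is not diverted by proton transfer or by amine addition to 16.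

Step 7
Reactants: 18 dienamine ester
Product: 19 methyl 2-hydroxycyclohepta-1,3-diene-1-carboxylate (chelated enol of the C1 β-keto ester with C3=C4) carrying the C5–C7 substituents unchanged
Conditions: AcOH–NaOAc, H2O–THF, 40 °C
Reagents that add atoms: water, O
Why: Hydrolysis of a vinylogous carbamate (C-protonation, then hydrolysis of the iminium ion) should free the β-keto ester under buffered conditions that leave the silyl ether, silylalkyne and alkenylsilane intact.

Step 8
Reactants: 19 β-keto ester
Product: 20 methyl 2-(triethylsilyloxy)cyclohepta-1,3-diene-1-carboxylate carrying the C5–C7 substituents unchanged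
Conditions: Et3SiOTf, Et3N, CH2Cl2, −78 → 0 °C
Reagents that add atoms: triethylsilyl trifluoromethanesulfonate, CC[Si](CC)(CC)OS(=O)(=O)C(F)(F)F
Why: O-silylation of an enolised β-keto ester should funnel all tautomers into one through-conjugated dienol ether, which masks C1 and removes the acidic proton before the hydride step.

Step 9
Reactants: 20 silyl dienol ether ester
Product: 21 [2-(triethylsilyloxy)cyclohepta-1,3-dien-1-yl]methanol carrying the C5–C7 substituents unchanged
Conditions: i-Bu2AlH (3 equiv), CH2Cl2, −78 °C; aq. potassium sodium tartrate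
Reagents that add atoms: none
Why: i-Bu2AlH reduction of a β-silyloxy dienoate to the allylic alcohol is standard ester reduction, and an oxygen donor is used because the amino analogue would be too unreactive and would expel the new alkoxide.

Step 10
Reactants: 21 dienol ether alcohol
Product: 23 2-(tert-butyldiphenylsilyloxymethyl)cyclohept-2-en-1-one with 5β-(3-silyloxypropyl) 5α-methyl 6α-(E)-silylethenyl 7β-silylpropargyl groups, via bis-silyl ether 22 (not isolated)
Conditions: t-BuPh2SiCl, imidazole, CH2Cl2, 0 °C → rt; then AcOH–H2O–THF, 0 °C → rt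
Reagents that add atoms: tert-butyl(chloro)diphenylsilane, CC(C)(C)[Si](Cl)(c1ccccc1)c1ccccc1
Why: Silylation of the primary alcohol followed by acid hydrolysis of the 1-silyloxy-1,3-diene, in which protonation at the diene terminus C4 (γ-protonation, giving the more delocalised oxocarbenium ion) should deliver the conjugated C2=C3 enone directly while the bulky, weakly basic silyl ether suppresses allylic ionisation.

Step 11
Reactants: 23 silylalkynyl enone
Product: 24 the corresponding 7β-(2-oxopropyl) enone (1,4-diketone) with all other groups unchanged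
Conditions: Ph3PAuCl (5 mol %), AgOTf (5 mol %), 1,4-dioxane–H2O, 40 °C
Reagents that add atoms: water, O
Why: Gold-catalysed Markovnikov alkyne hydration, assisted by 5-exo-dig participation of the C1 carbonyl and by the β-silicon effect, should give the α-silyl ketone, which loses silicon hydrolytically to leave the methyl ketone.

Step 12
Reactants: 24 alkenylsilane diketone
Product: 25 the corresponding 6α-[(E)-2-iodoethenyl] diketone
Conditions: N-iodosuccinimide, 2,6-lutidine, (CF3)2CHOH, 0 °C, dark
Reagents that add atoms: N-iodosuccinimide, O=C1CCC(=O)N1I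
Why: Electrophilic ipso-iododesilylation of an (E)-alkenylsilane proceeds with retention, and at this stage the only other alkene is the electron-poor enone.

Step 13
Reactants: 25 alkenyl iodide; 26 3-methylbut-2-enoic acid
Product: 28 the 6α-[(E)-2-(3-methylbut-2-enoyloxy)ethenyl] diketone, via cesium 3-methylbut-2-enoate 27 (not isolated)
Conditions: 26, Cs2CO3 (1 equiv each), toluene, rt; then 25, CuI (20 mol %), 1,10-phenanthroline (40 mol %), 80 °C
Reagents that add atoms: none
Why: Ullmann-type vinylic C–O coupling of an alkenyl iodide with a carboxylate on copper is stereoretentive, and with the preformed carboxylate as the only base the 1,4-diketone and C7 should be spared.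

Step 14
Reactants: 28 enol ester bis-silyl ether
Product: 29 the 5β-(3-hydroxypropyl) compound with the tert-butyldiphenylsilyl ether retained
Conditions: HF·pyridine, pyridine, THF, 0 °C
Reagents that add atoms: none
Why: Selective desilylation should succeed because a primary tert-butyldimethylsilyl ether is cleaved by buffered HF far faster than a tert-butyldiphenylsilyl ether, and no alcohol solvent is present to transesterify the enol ester.

Step 15
Reactants: 29 primary alcohol
Product: 30 the 5β-(3-oxopropyl) aldehyde
Conditions: Dess–Martin periodinane, CH2Cl2, 0 °C → rt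
Reagents that add atoms: none
Why: Dess–Martin oxidation converts the only free alcohol into the aldehyde under near-neutral conditions tolerated by enone, enol ester and silyl ether.

Step 16
Reactants: 30 aldehyde; 31 2-bromopropene
Product: 33 the (R)-configured 5β-(3-hydroxy-4-methylpent-4-enyl) allylic alcohol, via isopropenylchromium dichloride 32 (not isolated)
Conditions: 31, CrCl2 (4 equiv), NiCl2 (2 mol %), chiral 2-(oxazolin-2-yl)anilide methanesulfonamide ligand, Et3N, THF, rt
Reagents that add atoms: none
Why: Asymmetric Nozaki–Hiyama–Kishi alkenylation, in which the organochromium reagent adds only to the aldehyde beside ketones and esters and the chromium-bound ligand, remote from the ring centres, should fix Si-face attack and hence the (R)-carbinol by reagent control.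

Step 17
Reactants: 33 (R)-allylic alcohol
Product: 35 the (S)-configured 5β-(3-hydroperoxy-4-methylpent-4-enyl) compound with the tert-butyldiphenylsilyl ether retained, via allylic mesylate 34 (not isolated)
Conditions: Ms2O, Et3N (1 equiv each), CH2Cl2, −40 °C; then anhydrous H2O2 in Et2O (excess), 2,6-lutidine, −40 → 0 °C
Reagents that add atoms: hydrogen peroxide, OO
Why: Sulfonate perhydrolysis (displacement of a secondary allylic mesylate by H2O2) should run as SN2 with inversion, because the central methyl group does not stabilise the allyl cation that ionisation would need, no chloride is present, and the nearly neutral medium keeps peroxide anion away from enone and enol ester.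

Step 18
Reactants: 35 silyl-protected hydroperoxide
Product: 36 target CNP0216745.1 (5S,6S,7S in the numbering used here and S at the hydroperoxide carbon)
Conditions: HF·pyridine, pyridine, THF, 0 °C → rt
Reagents that add atoms: none
Why: Fluoride-mediated desilylation under pyridine-buffered conditions should free the primary allylic alcohol without triggering acid-induced cleavage of the hydroperoxide or acyl transfer from the enol ester.

Compound list
1 | (E)-(2-bromoethenyl)trimethylsilane | Br/C=C/[Si](C)(C)C | starting material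
2 | (S)-4-(tert-butyldimethylsilyloxy)cyclopent-2-en-1-one | O=C1C=C[C@@H](O[Si](C)(C)C(C)(C)C)C1 | starting material
3 | 3-bromo-1-(trimethylsilyl)prop-1-yne | BrCC#C[Si](C)(C)C | starting material
4 | (E)-2-(trimethylsilyl)ethenyllithium | [Li]/C=C/[Si](C)(C)C | intermediate
5 | lithium dimethyl[(E)-2-(trimethylsilyl)ethenyl]zincate | [Li+].C[Zn-](C)/C=C/[Si](C)(C)C | intermediate
6 | lithium dimethylzinc C1=C7 enolate (6α-alkenyl, 5β-silyloxy) | [Li+].C[Zn-](C)OC1=C[C@H](/C=C/[Si](C)(C)C)[C@@H](O[Si](C)(C)C(C)(C)C)C1 | intermediate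
7 | (2S,3R,4S)-4-(tert-butyldimethylsilyloxy)-3-[(E)-2-(trimethylsilyl)ethenyl]-2-[3-(trimethylsilyl)prop-2-ynyl]cyclopentan-1-one | O=C1C[C@H](O[Si](C)(C)C(C)(C)C)[C@@H](/C=C/[Si](C)(C)C)[C@@H]1CC#C[Si](C)(C)C | intermediate
8 | (4R,5S)-4-[(E)-2-(trimethylsilyl)ethenyl]-5-[3-(trimethylsilyl)prop-2-ynyl]cyclopent-2-en-1-one | O=C1C=C[C@@H](/C=C/[Si](C)(C)C)[C@@H]1CC#C[Si](C)(C)C | intermediate
9 | lithium C1=C4 enolate of the 5β-methyl adduct | [Li]OC1=C[C@H](C)[C@@H](/C=C/[Si](C)(C)C)[C@@H]1CC#C[Si](C)(C)C | intermediate
10 | (4R,5S)-3-methyl-4-[(E)-2-(trimethylsilyl)ethenyl]-5-[3-(trimethylsilyl)prop-2-ynyl]cyclopent-2-en-1-one | O=C1C=C(C)[C@@H](/C=C/[Si](C)(C)C)[C@@H]1CC#C[Si](C)(C)C | intermediate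
11 | (3-bromopropoxy)(tert-butyl)dimethylsilane | BrCCCO[Si](C)(C)C(C)(C)C | starting material
12 | 3-(tert-butyldimethylsilyloxy)propylmagnesium bromide | Br[Mg]CCCO[Si](C)(C)C(C)(C)C | intermediate
13 | C1=C4 trimethylsilyl enol ether of 14 | CC(C)(C)[Si](C)(C)OCCC[C@@]1(C)C=C(O[Si](C)(C)C)[C@@H](CC#C[Si](C)(C)C)[C@@H]1/C=C/[Si](C)(C)C | intermediate
14 | (2S,3R,4S)-4-[3-(tert-butyldimethylsilyloxy)propyl]-4-methyl-3-[(E)-2-(trimethylsilyl)ethenyl]-2-[3-(trimethylsilyl)prop-2-ynyl]cyclopentan-1-one | CC(C)(C)[Si](C)(C)OCCC[C@@]1(C)CC(=O)[C@@H](CC#C[Si](C)(C)C)[C@@H]1/C=C/[Si](C)(C)C | intermediate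
15 | C1=C4 pyrrolidine enamine of 14 | CC(C)(C)[Si](C)(C)OCCC[C@@]1(C)C=C(N2CCCC2)[C@@H](CC#C[Si](C)(C)C)[C@@H]1/C=C/[Si](C)(C)C | intermediate
16 | methyl propiolate | C#CC(=O)OC | starting material
17 | cis-fused methyl 1-(pyrrolidin-1-yl)bicyclo[3.2.0]hept-6-ene-7-carboxylate, cyclobutene on the α face | CC(C)(C)[Si](C)(C)OCCC[C@@]1(C)[C@@H]2C=C(C(=O)OC)[C@]2(N3CCCC3)[C@@H](CC#C[Si](C)(C)C)[C@@H]1/C=C/[Si](C)(C)C | intermediate
18 | methyl 2-(pyrrolidin-1-yl)cyclohepta-1,3-diene-1-carboxylate with the C5–C7 substituents of 15 | CC(C)(C)[Si](C)(C)OCCC[C@@]1(C)C=CC(C(=O)OC)=C(N2CCCC2)[C@@H](CC#C[Si](C)(C)C)[C@@H]1/C=C/[Si](C)(C)C | intermediate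
19 | methyl 2-hydroxycyclohepta-1,3-diene-1-carboxylate (enol of the β-keto ester) | CC(C)(C)[Si](C)(C)OCCC[C@@]1(C)C=CC(C(=O)OC)=C(O)[C@@H](CC#C[Si](C)(C)C)[C@@H]1/C=C/[Si](C)(C)C | intermediate
20 | methyl 2-(triethylsilyloxy)cyclohepta-1,3-diene-1-carboxylate | CC(C)(C)[Si](C)(C)OCCC[C@@]1(C)C=CC(C(=O)OC)=C(O[Si](CC)(CC)CC)[C@@H](CC#C[Si](C)(C)C)[C@@H]1/C=C/[Si](C)(C)C | intermediate
21 | [2-(triethylsilyloxy)cyclohepta-1,3-dien-1-yl]methanol | CC(C)(C)[Si](C)(C)OCCC[C@@]1(C)C=CC(CO)=C(O[Si](CC)(CC)CC)[C@@H](CC#C[Si](C)(C)C)[C@@H]1/C=C/[Si](C)(C)C | intermediate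
22 | tert-butyldiphenylsilyl ether of 21 | CC(C)(C)[Si](C)(C)OCCC[C@@]1(C)C=CC(CO[Si](c2ccccc2)(c2ccccc2)C(C)(C)C)=C(O[Si](CC)(CC)CC)[C@@H](CC#C[Si](C)(C)C)[C@@H]1/C=C/[Si](C)(C)C | intermediate
23 | 2-(tert-butyldiphenylsilyloxymethyl)cyclohept-2-en-1-one, 7β-silylpropargyl, 6α-silylethenyl | CC(C)(C)[Si](C)(C)OCCC[C@@]1(C)CC=C(CO[Si](c2ccccc2)(c2ccccc2)C(C)(C)C)C(=O)[C@@H](CC#C[Si](C)(C)C)[C@@H]1/C=C/[Si](C)(C)C | intermediate
24 | 7β-(2-oxopropyl) enone, 6α-silylethenyl | CC(C)(C)[Si](C)(C)OCCC[C@@]1(C)CC=C(CO[Si](c2ccccc2)(c2ccccc2)C(C)(C)C)C(=O)[C@@H](CC(C)=O)[C@@H]1/C=C/[Si](C)(C)C | intermediate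
25 | 6α-[(E)-2-iodoethenyl] diketone | CC(C)(C)[Si](C)(C)OCCC[C@@]1(C)CC=C(CO[Si](c2ccccc2)(c2ccccc2)C(C)(C)C)C(=O)[C@@H](CC(C)=O)[C@@H]1/C=C/I | intermediate
26 | 3-methylbut-2-enoic acid | CC(C)=CC(=O)O | starting material
27 | cesium 3-methylbut-2-enoate | [Cs+].CC(C)=CC(=O)[O-] | intermediate
28 | (E)-enol senecioate, both silyl ethers in place | CC(C)(C)[Si](C)(C)OCCC[C@@]1(C)CC=C(CO[Si](c2ccccc2)(c2ccccc2)C(C)(C)C)C(=O)[C@@H](CC(C)=O)[C@@H]1/C=C/OC(=O)C=C(C)C | intermediate
29 | 5β-(3-hydroxypropyl) enol senecioate | OCCC[C@@]1(C)CC=C(CO[Si](c2ccccc2)(c2ccccc2)C(C)(C)C)C(=O)[C@@H](CC(C)=O)[C@@H]1/C=C/OC(=O)C=C(C)C | intermediate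
30 | 5β-(3-oxopropyl) aldehyde | O=CCC[C@@]1(C)CC=C(CO[Si](c2ccccc2)(c2ccccc2)C(C)(C)C)C(=O)[C@@H](CC(C)=O)[C@@H]1/C=C/OC(=O)C=C(C)C | intermediate
31 | 2-bromopropene | C=C(C)Br | starting material
32 | isopropenylchromium dichloride (ligand not drawn) | C=C(C)[Cr](Cl)Cl | intermediate
33 | (R)-allylic alcohol | C=C(C)[C@@H](CC[C@@]1(C)CC=C(CO[Si](c2ccccc2)(c2ccccc2)C(C)(C)C)C(=O)[C@@H](CC(C)=O)[C@@H]1/C=C/OC(=O)C=C(C)C)O | intermediate
34 | (R)-allylic methanesulfonate | C=C(C)[C@@H](CC[C@@]1(C)CC=C(CO[Si](c2ccccc2)(c2ccccc2)C(C)(C)C)C(=O)[C@@H](CC(C)=O)[C@@H]1/C=C/OC(=O)C=C(C)C)OS(C)(=O)=O | intermediate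
35 | (S)-allylic hydroperoxide, tert-butyldiphenylsilyl ether | C=C(C)[C@H](CC[C@@]1(C)CC=C(CO[Si](c2ccccc2)(c2ccccc2)C(C)(C)C)C(=O)[C@@H](CC(C)=O)[C@@H]1/C=C/OC(=O)C=C(C)C)OO | intermediate
36 | CNP0216745.1 | C=C(C)[C@H](CC[C@@]1(C)CC=C(CO)C(=O)[C@@H](CC(C)=O)[C@@H]1/C=C/OC(=O)C=C(C)C)OO | target

Total step count: 18. Longest linear sequence: 18 steps (2 to 36). All other building blocks are purchased.

Steps most likely to fail

First, step 17. The allylic sulfonate may ionise, with loss of configuration or allylic transposition. Peroxide may also attack the enone or the enol ester before substitution is complete. The fallback gives up substitution for an ene reaction and sets out from 30. Wittig olefination with isopropylidenetriphenylphosphorane (i-PrPPh3I, NaN(SiMe3)2, THF, −78 °C), where the aldehyde should react ahead of the ketones, gives the prenyl compound F1. A Schenck ene reaction (O2, tetraphenylporphyrin, visible light, CH2Cl2, 0 °C) should touch only this electron-rich trisubstituted alkene. It has no facial bias and incomplete regiocontrol, so 35 would have to be separated by HPLC from its carbinol epimer F2 and from the tertiary allylic hydroperoxide F3. The route is rejoined at 35.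

Second, step 6. Bond formation at C4 next to the quaternary C5 may be slow. That would leave time for proton transfer within the zwitterion (open-chain Michael addition), for oligomerisation of the propiolate, or for drift of the enamine regiochemistry. The fallback replaces the neutral amine donor by a Lewis-acid-driven silyl enol ether cycloaddition and sets out from 13, isolated by a non-acidic work-up of step 4, so its regiochemistry is fixed by the conjugate addition. TiCl4-promoted [2+2] with 16 (CH2Cl2, −78 °C) gives the silyloxycyclobutene ester F4. Brief treatment with Et3N·3HF frees the cyclobutanol, which should cleave the C1–C4 bond by retro-aldol fragmentation. The route is rejoined at 19, and steps 5 and 7 are no longer needed.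

Third, step 13. Exchange at the hindered alkenyl iodide may be sluggish at a temperature at which aldol closure of the 1,4-diketone, epimerisation at C7 or erosion of the alkene geometry set in. The fallback inverts the polarity of the alkenyl partner and sets out from 25. Miyaura borylation (bis(pinacolato)diboron, PdCl2(dppf), KOPh, toluene, 50 °C) gives the alkenyl pinacol boronate F5. KHF2 in aqueous methanol gives the potassium alkenyltrifluoroborate F6. A Chan–Lam-type oxidative coupling with 26 (CuBr, DMAP, O2, 4 Å molecular sieves, MeCN, 60 °C) forms the enol ester with retention. The route is rejoined at 28.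

Further compounds
F1 | step 17 | 5β-(4-methylpent-3-enyl) analogue of 30 (prenyl compound) | CC(C)=CCC[C@@]1(C)CC=C(CO[Si](c2ccccc2)(c2ccccc2)C(C)(C)C)C(=O)[C@@H](CC(C)=O)[C@@H]1/C=C/OC(=O)C=C(C)C
F2 | step 17 | (R)-hydroperoxide, carbinol epimer of 35 | C=C(C)[C@@H](CC[C@@]1(C)CC=C(CO[Si](c2ccccc2)(c2ccccc2)C(C)(C)C)C(=O)[C@@H](CC(C)=O)[C@@H]1/C=C/OC(=O)C=C(C)C)OO
F3 | step 17 | tertiary allylic hydroperoxide, 5β-[(E)-4-hydroperoxy-4-methylpent-2-enyl] regioisomer | CC(C)(OO)/C=C/C[C@@]1(C)CC=C(CO[Si](c2ccccc2)(c2ccccc2)C(C)(C)C)C(=O)[C@@H](CC(C)=O)[C@@H]1/C=C/OC(=O)C=C(C)C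
F4 | step 6 | cis-fused methyl 1-(trimethylsilyloxy)bicyclo[3.2.0]hept-6-ene-7-carboxylate, cyclobutene on the α face | CC(C)(C)[Si](C)(C)OCCC[C@@]1(C)[C@@H]2C=C(C(=O)OC)[C@]2(O[Si](C)(C)C)[C@@H](CC#C[Si](C)(C)C)[C@@H]1/C=C/[Si](C)(C)C
F5 | step 13 | (E)-alkenyl pinacol boronate derived from 25 | CC(C)(C)[Si](C)(C)OCCC[C@@]1(C)CC=C(CO[Si](c2ccccc2)(c2ccccc2)C(C)(C)C)C(=O)[C@@H](CC(C)=O)[C@@H]1/C=C/B3OC(C)(C)C(C)(C)O3
F6 | step 13 | potassium (E)-alkenyltrifluoroborate derived from F5 | [K+].CC(C)(C)[Si](C)(C)OCCC[C@@]1(C)CC=C(CO[Si](c2ccccc2)(c2ccccc2)C(C)(C)C)C(=O)[C@@H](CC(C)=O)[C@@H]1/C=C/[B-](F)(F)F
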